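**Structural features**

The target is the 4-methoxybenzoate of a carotane (daucane)-type diol. A cyclopentane (C1, C2, C3, C3a, C8a; azulene locants are used for every bicyclic compound below) is fused through the C3a–C8a bond to a cycloheptene (C3a, C4, C5, C6=C7, C8, C8a). C3 carries the isopropyl group, C3a a tertiary hydroxyl, C8a the angular methyl group, C8 (secondary, allylic) the aroyloxy group, and C6 the methyl group of the trisubstituted C6=C7 bond. The four stereocentres C3, C3a, C8a and C8 are contiguous, and two of them (C3a, C8a) are fully substituted and vicinal. Isopropyl, OH, CH3 and aroyloxy all lie on one face, so the ring fusion is cis (3R,3aS,8S,8aR). C8a sits between two oxygen-bearing ring carbons, C8 and C3a. Inside the seven-membered ring this unit is a latent 2-methylcycloheptane-1,3-dione with a prochiral C8a; the key step exploits this C8–C8a–C3a unit by closing the cyclopentane (C3–C3a bond) onto one of its two carbonyl groups. Fragile groups are the tertiary β-hydroxy carbonyl array at the ketone stage (retro-aldol, β-elimination), the allylic ester (ionization, acyl shift to the cis tertiary OH) and the trisubstituted alkene. The real difficulty is the all-cis triad C3/C3a/C8a: a reagent that adds a substituent to C3a or C8a of a preformed bicycle must enter syn to groups on both neighbours. C8 and the alkene are comparatively easy.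

**Logic of the disconnections**

17 ⇒ 15 + 16. The ester C8–O–C(=O) bond is cut. The arene is the only part with no role in the stereochemical problem, so it is attached last. The forward step must acylate the secondary allylic hydroxyl at C8 and leave the tertiary C3a hydroxyl untouched.

15 ⇒ 14. The C8–H bond is cut (carbinol back to ketone). C8 stands 1,3 to the C3a hydroxyl, so a β-hydroxy enone can relay the C3a configuration to C8 through a chelate. This removes one stereocentre and gives a conjugated enone. The forward step must deliver hydride 1,2 and from the face away from the chelate.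

14 ⇒ 11 (through 12 and 13). The C6–CH3 bond is cut and the C6=C7 unsaturation is kept. An enone accepts the methyl group at C6 by conjugate addition, and re-oxidation restores the double bond. The forward step needs clean trapping of the enolate, dehydrogenation toward C6, and release of the C3a hydroxyl.

11 ⇒ 9 (through 10). The C6=C7 double bond is removed. The ketone at C8 has α-hydrogens only at C7 because C8a is quaternary, so dehydrogenation has one possible direction.

9 ⇒ 8 ⇒ 7. The isopropyl group is traced back through C=CH2 to an acetyl group. An acyl group at C3 is what makes C3 a nucleophile in the key step. The forward olefination must distinguish the acetyl group from the hindered ring ketone and must not epimerize C3.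

7 ⇒ 6 (key disconnection). The C3–C3a bond and the C2–H bond are cut. This opens the cyclopentane, returns C3a to a carbonyl group, and turns the bicyclic all-cis triad into an achiral monocycle with two enantiotopic carbonyl groups. Three stereocentres disappear at once. The forward step must choose one carbonyl group (absolute configuration), close only cis, and place the acetyl group cis to the new oxygen.

6 ⇒ 4 + 5. The C2=C3 double bond is cut by a cross-metathesis transform, which leaves a simple allyl group on C8a.

4 ⇒ 2 + 3 and 2 ⇒ 1. The C8a–C1 and C8a–CH3 bonds are cut. Both are alkylations at the carbon between the two carbonyl groups, and 1 is a commercial seven-membered ring.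

**Other disconnections considered**

Alternative 1: the first idea is to cut the C6=C7 bond and close the seven-membered ring last by ring-closing metathesis of the cyclopentane diene A1 (second-generation Grubbs catalyst), which would give 14. A1 already contains the whole C3/C3a/C8a triad, so the metathesis solves none of the stereochemistry. To make A1, a 3-methylbut-3-enyl nucleophile would have to add to a cyclopentanone carbonyl (C3a) syn to the larger acyl branch of the adjacent quaternary C8a, and C8a itself would have to be set cis to the isopropyl group in a separate step. The chosen plan sets all three centres in one ring closure and buys the seven-membered ring.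

Alternative 2: the seven-membered ring is cut at C3a–C8a and C6–C7, with the C3a oxygen drawn from a furan. The forward key step is a dearomatizing intramolecular (4+3) cycloaddition of the oxyallyl cation from the furan-tethered α-chloro ketone A2 (base, trifluoroethanol) to the oxygen-bridged tricycle A3. Hydrogenation of its C4=C5 bond and β-elimination of the bridge would give 14. This is the shortest plan, and the stereocentre at C3 should control the furan face. Its weakness is C8a. In A3 the new cyclopentane must span the bridgehead C3a and the equatorial position at C8a. In the flattened chair of an 8-oxabicyclo[3.2.1]octan-3-one the bridgehead exo bond makes a dihedral angle near 80° with an equatorial neighbour and near 40° with an axial one. A three-atom tether should therefore prefer the axial position, which is the C8a epimer with the angular methyl trans to the C3a oxygen. The route to A2 also needs an electrophilic chlorination next to an electron-rich furan. In the chosen plan the cis fusion follows from tether length and not from a preference.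

Alternative 3: one ring carbon (C7) is deleted, so that 14 would come from the cis-hydrindanone A4 by single-carbon insertion: cyclopropanation of its silyl enol ether to A5, then FeCl3-induced ring opening and loss of HCl. The insertion is regiochemically sound, but A4 carries the same all-cis triad as the target, so the hard part is only moved. A Hajos–Parrish-type aldol would give the cis OH/CH3 hydrindane, but with an oxygen at C1 where none is wanted, no isopropyl group at C3, and the ketone at the wrong ring position. Correcting these costs more steps than starting from the seven-membered dione.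

Key step: step 4

Assumption: a model does not reliably predict which enantiotopic carbonyl group the copper hydride ligated by DTBM-SEGPHOS selects in this dione; the ligand enantiomer that furnishes (3S,3aS,8aS)-7 is the one used. The relative configuration does not depend on this choice.

**Route**

Step 1
Reactants: 1 cycloheptane-1,3-dione
Product: 2 2-methylcycloheptane-1,3-dione
Conditions: MeI, K2CO3, acetone, 50 °C
Reagents that add atoms: iodomethane (CI)
Why: C-alkylation of the β-diketone enolate at the carbon between the two carbonyl groups, which should give the 2-methyl dione.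

Step 2
Reactants: 2 2-methylcycloheptane-1,3-dione; 3 allyl methyl carbonate
Product: 4 2-methyl-2-(prop-2-en-1-yl)cycloheptane-1,3-dione
Conditions: Pd(PPh3)4 (2 mol %), THF, 40 °C
Reagents that add atoms: allyl methyl carbonate 3 (C=CCOC(=O)OC)
Why: Tsuji–Trost allylation under neutral conditions; the methoxide set free from the carbonate deprotonates the dione, and any O-allyl product re-ionizes on palladium, so the C-allylated quaternary dione should accumulate.

Step 3
Reactants: 4 2-methyl-2-(prop-2-en-1-yl)cycloheptane-1,3-dione; 5 but-3-en-2-one
Product: 6 2-methyl-2-[(2E)-4-oxopent-2-en-1-yl]cycloheptane-1,3-dione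
Conditions: second-generation Grubbs catalyst (3 mol %), but-3-en-2-one (3 equiv), CH2Cl2, 40 °C
Reagents that add atoms: but-3-en-2-one 5 (CC(=O)C=C)
Why: Olefin cross-metathesis between a monosubstituted alkene and an electron-poor vinyl ketone; the conjugated E-enone is the thermodynamic product and should not re-enter metathesis.

Step 4
Reactants: 6 2-methyl-2-[(2E)-4-oxopent-2-en-1-yl]cycloheptane-1,3-dione
Product: 7 (3S,3aS,8aS)-3-acetyl-3a-{[dimethyl(phenyl)silyl]oxy}-8a-methyloctahydroazulen-8(1H)-one
Conditions: Cu(OAc)2 (5 mol %), DTBM-SEGPHOS (5.5 mol %, enantiomer chosen for the configuration of 7), PhMe2SiH (1.3 equiv), toluene, −20 °C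
Reagents that add atoms: dimethylphenylsilane (C[SiH](C)c1ccccc1)
Why: Monovalent copper hydride, formed from divalent Cu(OAc)2 and the silane, adds hydride to C2 of the s-cis enone to give the Z copper enolate, whose C3 attacks one ring carbonyl (the future C3a) in a copper-bridged chair (Zimmerman–Traxler) array; silyl transfer from PhMe2SiH to the copper alkoxide releases 7 and regenerates the hydride. The closest known reaction type is the copper hydride-catalysed enantioselective intramolecular reductive aldol cyclization of enones and enoates onto ketones, including the desymmetrization of 2,2-disubstituted cyclic 1,3-diones. The ring closed is the cyclopentane, by 5-exo-trig (enolexo) attack that forms C3–C3a. For C3a and C8a, the two-atom link C1–C2 lets C3 reach only the carbonyl face on the side of C1, so the new bond is cis to C8a–C1 and the oxygen is pushed cis to the angular methyl group (cis fusion by geometry). For C3, the Z enolate in the closed chair holds the acetyl group on the copper bridge together with the C3a oxygen, which places it cis to that oxygen. The absolute configuration is set by the chiral bisphosphine, which decides which of the two enantiotopic carbonyl groups is attacked and thereby fixes C8a, C3a and C3 together. The step needs 1,4-hydride addition to the unhindered acyclic enone ahead of 1,2-reduction of a ketone (low temperature, limited silane) and ring closure ahead of silylation of the enolate (intramolecular five-ring aldol).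

Step 5
Reactants: 7 (3S,3aS,8aS)-3-acetyl-3a-{[dimethyl(phenyl)silyl]oxy}-8a-methyloctahydroazulen-8(1H)-one
Product: 8 (3R,3aS,8aS)-3a-{[dimethyl(phenyl)silyl]oxy}-8a-methyl-3-(prop-1-en-2-yl)octahydroazulen-8(1H)-one
Conditions: Zn, CH2Br2, TiCl4, THF, 0 °C to rt
Reagents that add atoms: dibromomethane (BrCBr)
Why: Takai–Lombardo methylenation; the non-basic gem-dimetallic reagent should olefinate the methyl ketone without enolizing it, so C3 keeps its configuration, and the ring ketone next to quaternary C8a should react much more slowly.

Step 6
Reactants: 8 (3R,3aS,8aS)-3a-{[dimethyl(phenyl)silyl]oxy}-8a-methyl-3-(prop-1-en-2-yl)octahydroazulen-8(1H)-one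
Product: 9 (3R,3aS,8aS)-3a-{[dimethyl(phenyl)silyl]oxy}-8a-methyl-3-(propan-2-yl)octahydroazulen-8(1H)-one
Conditions: H2 (1 atm), Pd/C, EtOAc, rt
Reagents that add atoms: none
Why: Heterogeneous hydrogenation of the 1,1-disubstituted alkene; no stereocentre is formed, and the hindered ketone and the silyl ether should be inert.

Step 7
Reactants: 9 (3R,3aS,8aS)-3a-{[dimethyl(phenyl)silyl]oxy}-8a-methyl-3-(propan-2-yl)octahydroazulen-8(1H)-one
Product: 11 (3R,3aS,8aS)-3a-{[dimethyl(phenyl)silyl]oxy}-8a-methyl-3-(propan-2-yl)-2,3,3a,4,5,8a-hexahydroazulen-8(1H)-one, via trimethylsilyl enol ether 10 (not isolated)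
Conditions: LDA, TMSCl, THF, −78 °C; then Pd(OAc)2 (10 mol %), O2 (1 atm), DMSO, rt
Reagents that add atoms: none
Why: Saegusa–Ito oxidation; only C7 carries α-hydrogens because C8a is quaternary, so the enol silane and the C6=C7 enone can form in one direction only.

Step 8
Reactants: 11 (3R,3aS,8aS)-3a-{[dimethyl(phenyl)silyl]oxy}-8a-methyl-3-(propan-2-yl)-2,3,3a,4,5,8a-hexahydroazulen-8(1H)-one
Product: 14 (3R,3aS,8aS)-3a-hydroxy-6,8a-dimethyl-3-(propan-2-yl)-2,3,3a,4,5,8a-hexahydroazulen-8(1H)-one, via trimethylsilyl enol ether 12 (not isolated), via silyl ether enone 13 (not isolated)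
Conditions: Me2CuLi, TMSCl, THF, −78 °C; then Pd(OAc)2 (10 mol %), O2 (1 atm), DMSO, rt; then 1 M HCl, THF, 0 °C
Reagents that add atoms: lithium dimethylcuprate ([Li+].C[Cu-]C)
Why: Silyl-accelerated cuprate conjugate addition places the methyl group on C6 and traps the enolate as its enol silane; a second Saegusa–Ito oxidation restores C6=C7 and erases the transient C6 stereocentre. Dilute acid then cleaves the tertiary silyl ether to free the C3a hydroxyl for the next step.

Step 9
Reactants: 14 (3R,3aS,8aS)-3a-hydroxy-6,8a-dimethyl-3-(propan-2-yl)-2,3,3a,4,5,8a-hexahydroazulen-8(1H)-one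
Product: 15 (3R,3aS,8S,8aR)-6,8a-dimethyl-3-(propan-2-yl)-1,2,3,4,5,8-hexahydroazulene-3a,8(8aH)-diol
Conditions: Et2BOMe, THF/MeOH 4:1, −78 °C; NaBH4, −78 °C; then AcOH, MeOH
Reagents that add atoms: none
Why: Narasaka–Prasad reduction; the diethylboron chelate ties the C3a oxygen to the C8 carbonyl oxygen, and external borohydride should attack C8 1,2 from the face away from the boron bridge, so that both C–O bonds end up cis (syn-1,3-diol, 8S).

Step 10
Reactants: 15 (3R,3aS,8S,8aR)-6,8a-dimethyl-3-(propan-2-yl)-1,2,3,4,5,8-hexahydroazulene-3a,8(8aH)-diol; 16 4-methoxybenzoyl chloride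
Product: 17 (3R,3aS,8S,8aR)-3a-hydroxy-6,8a-dimethyl-3-(propan-2-yl)-1,2,3,3a,4,5,8,8a-octahydroazulen-8-yl 4-methoxybenzoate
Conditions: pyridine, DMAP (cat.), CH2Cl2, 0 °C to rt
Reagents that add atoms: 4-methoxybenzoyl chloride 16 (COc1ccc(cc1)C(Cl)=O)
Why: DMAP-catalysed acylation; the secondary allylic hydroxyl at C8 should react, while the tertiary ring-fusion hydroxyl is too hindered to compete, and no stereocentre is touched.

**Compound list**

1 | cycloheptane-1,3-dione | O=C1CCCCC(=O)C1 | starting material
2 | 2-methylcycloheptane-1,3-dione | CC1C(=O)CCCCC1=O | intermediate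
3 | allyl methyl carbonate (methyl prop-2-en-1-yl carbonate) | C=CCOC(=O)OC | starting material
4 | 2-methyl-2-(prop-2-en-1-yl)cycloheptane-1,3-dione | C=CCC1(C)C(=O)CCCCC1=O | intermediate
5 | but-3-en-2-one | CC(=O)C=C | starting material
6 | 2-methyl-2-[(2E)-4-oxopent-2-en-1-yl]cycloheptane-1,3-dione | CC(=O)/C=C/CC1(C)C(=O)CCCCC1=O | intermediate
7 | (3S,3aS,8aS)-3-acetyl-3a-{[dimethyl(phenyl)silyl]oxy}-8a-methyloctahydroazulen-8(1H)-one (acetyl, silyloxy and angular methyl on one face) | O=C1CCCC[C@]2(O[Si](C)(C)c3ccccc3)[C@@H](C(C)=O)CC[C@]12C | intermediate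
8 | (3R,3aS,8aS)-3a-{[dimethyl(phenyl)silyl]oxy}-8a-methyl-3-(prop-1-en-2-yl)octahydroazulen-8(1H)-one | O=C1CCCC[C@]2(O[Si](C)(C)c3ccccc3)[C@@H](C(C)=C)CC[C@]12C | intermediate
9 | (3R,3aS,8aS)-3a-{[dimethyl(phenyl)silyl]oxy}-8a-methyl-3-(propan-2-yl)octahydroazulen-8(1H)-one | O=C1CCCC[C@]2(O[Si](C)(C)c3ccccc3)[C@@H](C(C)C)CC[C@]12C | intermediate
10 | trimethylsilyl enol ether of 9 (C7=C8, OSiMe3 on C8) | C[Si](C)(C)OC1=CCCC[C@]2(O[Si](C)(C)c3ccccc3)[C@@H](C(C)C)CC[C@]12C | intermediate
11 | (3R,3aS,8aS)-3a-{[dimethyl(phenyl)silyl]oxy}-8a-methyl-3-(propan-2-yl)-2,3,3a,4,5,8a-hexahydroazulen-8(1H)-one (C6=C7 enone) | O=C1C=CCC[C@]2(O[Si](C)(C)c3ccccc3)[C@@H](C(C)C)CC[C@]12C | intermediate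
12 | trimethylsilyl enol ether of the 6-methyl ketone (C7=C8, OSiMe3 on C8, both C6 epimers) | C[Si](C)(C)OC1=CC(C)CC[C@]2(O[Si](C)(C)c3ccccc3)[C@@H](C(C)C)CC[C@]12C | intermediate
13 | (3R,3aS,8aS)-3a-{[dimethyl(phenyl)silyl]oxy}-6,8a-dimethyl-3-(propan-2-yl)-2,3,3a,4,5,8a-hexahydroazulen-8(1H)-one | O=C1C=C(C)CC[C@]2(O[Si](C)(C)c3ccccc3)[C@@H](C(C)C)CC[C@]12C | intermediate
14 | (3R,3aS,8aS)-3a-hydroxy-6,8a-dimethyl-3-(propan-2-yl)-2,3,3a,4,5,8a-hexahydroazulen-8(1H)-one | O=C1C=C(C)CC[C@]2(O)[C@@H](C(C)C)CC[C@]12C | intermediate
15 | (3R,3aS,8S,8aR)-6,8a-dimethyl-3-(propan-2-yl)-1,2,3,4,5,8-hexahydroazulene-3a,8(8aH)-diol | O[C@H]1C=C(C)CC[C@]2(O)[C@@H](C(C)C)CC[C@]12C | intermediate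
16 | 4-methoxybenzoyl chloride | COc1ccc(cc1)C(Cl)=O | starting material
17 | (3R,3aS,8S,8aR)-3a-hydroxy-6,8a-dimethyl-3-(propan-2-yl)-1,2,3,3a,4,5,8,8a-octahydroazulen-8-yl 4-methoxybenzoate | COc1ccc(C(=O)O[C@H]2C=C(C)CC[C@]3(O)[C@@H](C(C)C)CC[C@]23C)cc1 | target

Total step count: 10. Longest linear sequence: 10 steps (1 to 17).

**Least certain steps**

Step 4 (key step). The most likely failures are weak discrimination between the two enantiotopic carbonyl groups, or slow silylation of the hindered tertiary copper alkoxide. The second would stall turnover and let plain conjugate reduction or over-reduction of a ketone take over. The fallback replaces the metal hydride by enamine catalysis. From 6, the enone C=C bond is hydrogenated (H2, Pd/C) to 2-methyl-2-(4-oxopentyl)cycloheptane-1,3-dione F1. F1 is cyclized by an amine-catalysed (proline-type) intramolecular 5-enolexo aldol desymmetrization to (3S,3aS,8aS)-3-acetyl-3a-hydroxy-8a-methyloctahydroazulen-8(1H)-one F2. The cis fusion is again forced by the tether. The acetyl group is epimerizable under these conditions and should settle cis to the hydroxyl through its hydrogen bond. Silylation of F2 with PhMe2SiCl and imidazole returns to the route at 7.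

Step 5. The most likely failure is loss of chemoselectivity between the acetyl group and the ring ketone, or cleavage of the silyl ether by the Lewis-acidic reagent. The fallback forms the alkene by addition and elimination instead of carbonyl olefination. From 7, MeMgCl/CeCl3 at −78 °C should add to the less hindered acetyl group without enolization and give (3R,3aS,8aS)-3a-{[dimethyl(phenyl)silyl]oxy}-3-(2-hydroxypropan-2-yl)-8a-methyloctahydroazulen-8(1H)-one F3. Syn-dehydration of F3 with the Burgess reagent toward a methyl group returns to the route at 8.

Step 3. The most likely failure is slow cross-metathesis of the allyl group next to the quaternary centre while the vinyl ketone homodimerizes and consumes the catalyst. The fallback builds the enone by carbonyl olefination. From 4, ozonolysis (O3, then Me2S) gives 2-(1-methyl-2,7-dioxocycloheptyl)acetaldehyde F4. A Wittig reaction of F4 with the stabilized ylide 1-(triphenyl-λ5-phosphanylidene)propan-2-one should give the E-enone and returns to the route at 6.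

Step 9. The most likely failure is poor facial selectivity if the hindered tertiary hydroxyl does not form the boron chelate. The fallback sets C8 by inversion during esterification. From 14, hydroxyl-directed reduction with Me4NBH(OAc)3 (Evans–Saksena, internal hydride delivery from the C3a oxygen) should give the anti diol (3R,3aS,8R,8aR)-6,8a-dimethyl-3-(propan-2-yl)-1,2,3,4,5,8-hexahydroazulene-3a,8(8aH)-diol F5. A Mitsunobu esterification of F5 with 4-methoxybenzoic acid (PPh3, DIAD) inverts C8 and returns to the route directly at 17.

**Further compounds**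

F1 | step 4 | 2-methyl-2-(4-oxopentyl)cycloheptane-1,3-dione | CC(=O)CCCC1(C)C(=O)CCCCC1=O
F2 | step 4 | (3S,3aS,8aS)-3-acetyl-3a-hydroxy-8a-methyloctahydroazulen-8(1H)-one | O=C1CCCC[C@]2(O)[C@@H](C(C)=O)CC[C@]12C
F3 | step 5 | (3R,3aS,8aS)-3a-{[dimethyl(phenyl)silyl]oxy}-3-(2-hydroxypropan-2-yl)-8a-methyloctahydroazulen-8(1H)-one | O=C1CCCC[C@]2(O[Si](C)(C)c3ccccc3)[C@@H](C(C)(C)O)CC[C@]12C
F4 | step 3 | 2-(1-methyl-2,7-dioxocycloheptyl)acetaldehyde | O=CCC1(C)C(=O)CCCCC1=O
F5 | step 9 | (3R,3aS,8R,8aR)-6,8a-dimethyl-3-(propan-2-yl)-1,2,3,4,5,8-hexahydroazulene-3a,8(8aH)-diol | O[C@@H]1C=C(C)CC[C@]2(O)[C@@H](C(C)C)CC[C@]12C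
A1 | alternative 1 | 1-[(1S,2S,3R)-2-hydroxy-1-methyl-2-(3-methylbut-3-en-1-yl)-3-(propan-2-yl)cyclopentyl]prop-2-en-1-one | C=CC(=O)[C@@]1(C)CC[C@H](C(C)C)[C@@]1(O)CCC(C)=C
A2 | alternative 2 | (6R)-3-chloro-3,7-dimethyl-6-(5-methylfuran-2-yl)octan-2-one (both C3 epimers) | CC(=O)C(C)(Cl)CC[C@H](C(C)C)c1ccc(C)o1
A3 | alternative 2 | (1S,2R,5S,8R)-5,8-dimethyl-2-(propan-2-yl)-11-oxatricyclo[6.2.1.0(1,5)]undec-9-en-6-one | O=C1C[C@]2(C)C=C[C@]3(O2)[C@@H](C(C)C)CC[C@]13C
A4 | alternative 3 | (3R,3aS,7aS)-3a-hydroxy-6,7a-dimethyl-3-(propan-2-yl)octahydro-7H-inden-7-one (both C6 epimers) | O=C1C(C)CC[C@]2(O)[C@@H](C(C)C)CC[C@]12C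
A5 | alternative 3 | trimethylsilyloxycyclopropane from the C6–C7 enol silane of A4 (new CH2 bridging C6 and C7) | C[Si](C)(C)OC12CC2(C)CC[C@]3(O)[C@@H](C(C)C)CC[C@]13C
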